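**Plan**
- Retrosynthetic cuts: (a) the diaryl ether bond between a ring A oxygen and the ether carbon of ring B; (b) the C–C bonds of ring B that a malonate Michael–Claisen annulation makes on a methyl enone; (c) the bond between the second and third chain carbons counted from the carbinol (Grignard/epoxide); (d) the Z-alkene (Wittig).
- Enabling feature: in ring B the ether carbon lies between two hydroxyl-bearing carbons and para to the carbon carrying the carbinol. One oxidation level lower, ring B is a 5-substituted cyclohexane-1,3-dione whose C2 (the future ether carbon) accepts a diazo group.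
- Forward order: ring A chain (Sonogashira, Z-Wittig), then coupling to the glycidol-derived epoxide, then annulation of the dione (latent ring B), then closure of the 22-membered ring by carbenoid O–H insertion, then aromatisation of ring B and desilylation.
- Stereochemistry: the single (R)-carbinol is C2 of (S)-glycidol, and no bond to it is broken at any stage. The Z-alkene comes from a salt-free Wittig reaction.
- Protecting groups: ring A phenols as TBS ethers (cleaved by methoxide during the annulation), the carbinol as a TIPS ether (survives hot base and mild acid).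

Key step: step 16

Remark: 6-chlorohexan-1-ol (8) is taken as a further commercial starting material; 26 is drawn as the diketone although its enol should prevail, and the undefined ring centres in 21–23, 26 and 27 are of no consequence because they end in aromatic ring B.

**Step 1**
Reactants: 1 1-bromo-3,5-dimethoxybenzene; 2 hex-5-yn-1-ol
Product: 3 6-(3,5-dimethoxyphenyl)hex-5-yn-1-ol
Conditions: PdCl2(PPh3)2 (2 mol %), CuI (4 mol %), Et3N, 70 °C
Reagents that add atoms: none
Why: Sonogashira coupling of an aryl bromide with a terminal alkyne, which tolerates the free primary alcohol.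

**Step 2**
Reactants: 3 6-(3,5-dimethoxyphenyl)hex-5-yn-1-ol
Product: 4 6-(3,5-dimethoxyphenyl)hexan-1-ol
Conditions: H2 (1 atm), Pd/C, EtOAc, rt
Reagents that add atoms: none
Why: heterogeneous catalytic hydrogenation should saturate the aryl alkyne without touching the aryl methyl ethers or the alcohol.

**Step 3**
Reactants: 4 6-(3,5-dimethoxyphenyl)hexan-1-ol
Product: 5 5-(6-bromohexyl)benzene-1,3-diol
Conditions: 48% aq HBr, AcOH, reflux
Reagents that add atoms: hydrogen bromide, Br
Why: hot HBr cleaves both aryl methyl ethers (bromide attack at methyl) and converts the primary alcohol into the bromide in the same operation, the classical acid demethylation of 5-alkylresorcinol dimethyl ethers.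

**Step 4**
Reactants: 5 5-(6-bromohexyl)benzene-1,3-diol
Product: 6 1-(6-bromohexyl)-3,5-bis(tert-butyldimethylsilyloxy)benzene
Conditions: TBSCl, imidazole, CH2Cl2, 0 °C → rt
Reagents that add atoms: tert-butyldimethylsilyl chloride, CC(C)(C)[Si](C)(C)Cl
Why: standard imidazole-mediated silylation of phenols, fast enough at low temperature that the primary bromide is not alkylated.

**Step 5**
Reactants: 6 1-(6-bromohexyl)-3,5-bis(tert-butyldimethylsilyloxy)benzene
Product: 7 {6-[3,5-bis(tert-butyldimethylsilyloxy)phenyl]hexyl}triphenylphosphonium bromide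
Conditions: PPh3, MeCN, reflux
Reagents that add atoms: triphenylphosphine, c1ccc(cc1)P(c1ccccc1)c1ccccc1
Why: SN2 quaternisation of triphenylphosphine by a primary alkyl bromide; the aryl silyl ethers are inert to these neutral conditions.

**Step 6**
Reactants: 8 6-chlorohexan-1-ol
Product: 9 6-chlorohexanal
Conditions: TEMPO (10 mol %), PhI(OAc)2, CH2Cl2, rt
Reagents that add atoms: none
Why: oxoammonium-mediated (TEMPO/PhI(OAc)2) oxidation of a primary alcohol stops at the aldehyde and leaves the alkyl chloride alone.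

**Step 7**
Reactants: 7 {6-[3,5-bis(tert-butyldimethylsilyloxy)phenyl]hexyl}triphenylphosphonium bromide; 9 6-chlorohexanal
Product: 11 1,3-bis(tert-butyldimethylsilyloxy)-5-[(6Z)-12-chlorododec-6-en-1-yl]benzene, via phosphonium ylide 10 (not isolated)
Conditions: NaN(SiMe3)2, THF, −78 → 0 °C; then 9, −78 °C → rt
Reagents that add atoms: none
Why: Wittig olefination of a non-stabilised ylide under lithium-free conditions should give the Z-alkene by kinetic formation of the cis-oxaphosphetane, and the primary chloride is not attacked by the ylide at low temperature.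

**Step 8**
Reactants: 12 (S)-glycidol
Product: 13 (R)-2-{[(4-methoxybenzyl)oxy]methyl}oxirane
Conditions: NaH, 4-methoxybenzyl chloride, Bu4NI (cat.), THF/DMF, 0 °C → rt
Reagents that add atoms: 4-methoxybenzyl chloride, COc1ccc(CCl)cc1
Why: Williamson etherification of the primary alkoxide leaves the stereocentre untouched, the descriptor changing from S to R only through the CIP priorities.

**Step 9**
Reactants: 11 1,3-bis(tert-butyldimethylsilyloxy)-5-[(6Z)-12-chlorododec-6-en-1-yl]benzene; 13 (R)-2-{[(4-methoxybenzyl)oxy]methyl}oxirane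
Product: 15 (2R,9Z)-15-[3,5-bis(tert-butyldimethylsilyloxy)phenyl]-1-[(4-methoxybenzyl)oxy]pentadec-9-en-2-ol, via alkylmagnesium chloride 14 (not isolated)
Conditions: Mg, I2 (cat.), THF, reflux; then 13, CuI (10 mol %), THF, −30 → 0 °C
Reagents that add atoms: none
Why: copper-catalysed Grignard opening of a terminal epoxide occurs at the unsubstituted carbon, so the C–O bond at the stereocentre stays intact and the (R)-carbinol is carried over from glycidol with retention.

**Step 10**
Reactants: 15 (2R,9Z)-15-[3,5-bis(tert-butyldimethylsilyloxy)phenyl]-1-[(4-methoxybenzyl)oxy]pentadec-9-en-2-ol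
Product: 16 triisopropylsilyl ether of 15 at the C2 hydroxyl, (2R,9Z)
Conditions: TIPSOTf, 2,6-lutidine, CH2Cl2, 0 °C → rt
Reagents that add atoms: triisopropylsilyl trifluoromethanesulfonate, CC(C)[Si](OS(=O)(=O)C(F)(F)F)(C(C)C)C(C)C
Why: silyl triflate silylation of a secondary alcohol; TIPS is chosen because it should survive the hot alkoxide, hydroxide and mild acid of step 14.

**Step 11**
Reactants: 16 triisopropylsilyl ether of 15
Product: 17 (2R,9Z)-15-[3,5-bis(tert-butyldimethylsilyloxy)phenyl]-2-(triisopropylsilyloxy)pentadec-9-en-1-ol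
Conditions: DDQ, CH2Cl2/pH 7 phosphate buffer, 0 °C → rt
Reagents that add atoms: none
Why: oxidative cleavage of a 4-methoxybenzyl ether by benzylic hydride abstraction and hydrolysis of the oxocarbenium ion, conditions to which silyl ethers and the isolated Z-alkene are inert.

**Step 12**
Reactants: 17 (2R,9Z)-15-[3,5-bis(tert-butyldimethylsilyloxy)phenyl]-2-(triisopropylsilyloxy)pentadec-9-en-1-ol
Product: 18 (2R,9Z)-15-[3,5-bis(tert-butyldimethylsilyloxy)phenyl]-2-(triisopropylsilyloxy)pentadec-9-enal
Conditions: Dess–Martin periodinane, CH2Cl2, 0 °C → rt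
Reagents that add atoms: none
Why: Dess–Martin oxidation is non-basic and should deliver the α-silyloxy aldehyde without epimerisation; it is used directly.

**Step 13**
Reactants: 18 (2R,9Z)-15-[3,5-bis(tert-butyldimethylsilyloxy)phenyl]-2-(triisopropylsilyloxy)pentadec-9-enal
Product: 19 (3E,5R,12Z)-18-[3,5-bis(tert-butyldimethylsilyloxy)phenyl]-5-(triisopropylsilyloxy)octadeca-3,12-dien-2-one
Conditions: Ph3P=CHC(O)CH3, toluene, 80 °C
Reagents that add atoms: 1-(triphenylphosphoranylidene)propan-2-one, CC(=O)C=P(c1ccccc1)(c1ccccc1)c1ccccc1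
Why: Wittig reaction of a stabilised ylide gives the (E)-enone under neutral conditions that leave the adjacent stereocentre intact.

**Step 14**
Reactants: 19 (3E,5R,12Z)-18-[3,5-bis(tert-butyldimethylsilyloxy)phenyl]-5-(triisopropylsilyloxy)octadeca-3,12-dien-2-one; 20 dimethyl malonate
Product: 24 5-[(1R,8Z)-14-(3,5-dihydroxyphenyl)-1-(triisopropylsilyloxy)tetradec-8-en-1-yl]cyclohexane-1,3-dione, via Michael adduct 21 (not isolated), via cyclic keto ester 22 (not isolated), via keto acid 23 (not isolated)
Conditions: dimethyl malonate (1.5 equiv), NaOMe (0.2 equiv), MeOH, 0 °C → rt; then NaOMe (3.5 equiv), reflux; 2 M aq NaOH, reflux; aq HCl to pH 3, 70 °C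
Reagents that add atoms: none
Why: malonate Michael addition to the enone, Claisen (Dieckmann-type) closure of the methyl ketone enolate onto a malonate ester, saponification and decarboxylation of the β-keto acid form the classical route to 5-substituted cyclohexane-1,3-diones; methoxide also cleaves both aryl silyl ethers while the TIPS ether should hold, and the ring carbon bearing the side chain is not stereogenic in the symmetric dione, so the facial course of the addition is immaterial.

**Step 15**
Reactants: 24 5-[(1R,8Z)-14-(3,5-dihydroxyphenyl)-1-(triisopropylsilyloxy)tetradec-8-en-1-yl]cyclohexane-1,3-dione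
Product: 25 2-diazo-5-[(1R,8Z)-14-(3,5-dihydroxyphenyl)-1-(triisopropylsilyloxy)tetradec-8-en-1-yl]cyclohexane-1,3-dione
Conditions: 4-acetamidobenzenesulfonyl azide, Et3N, MeCN, 0 °C → rt
Reagents that add atoms: 4-acetamidobenzenesulfonyl azide, CC(=O)Nc1ccc(cc1)S(=O)(=O)N=[N+]=[N-]
Why: Regitz diazo transfer takes place at C2 of the dione, whose enolate forms with triethylamine far more readily than a phenoxide, so the free ring A hydroxyls should stay untouched.

**Step 16**
Reactants: 25 2-diazo-5-[(1R,8Z)-14-(3,5-dihydroxyphenyl)-1-(triisopropylsilyloxy)tetradec-8-en-1-yl]cyclohexane-1,3-dione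
Product: 26 22-membered macrocyclic 2-aryloxycyclohexane-1,3-dione (one ring A oxygen bonded to C2 of the dione, one ring A hydroxyl free, (R)-carbinol TIPS ether, Z-alkene)
Conditions: Rh2(OAc)4 (5 mol %), benzene, 80 °C, syringe-pump addition of 25 over 12 h, final 1 mM
Reagents that add atoms: none
Why: Loss of dinitrogen from 25 at Rh2(OAc)4 should generate a dirhodium-bound carbene at C2 of the dione, made strongly electrophilic by its two carbonyl neighbours; attack of a ring A hydroxyl oxygen followed by transfer of the hydroxyl proton and release of the catalyst amounts to a formal O–H insertion that forms the aryl ether bond. The closest known reaction type is the Rh2(OAc)4-catalysed O–H insertion of cyclic 2-diazo-1,3-diones into phenols, here run intramolecularly in the manner of known macrocyclising carbenoid O–H insertions. The 22-membered ring closes end to end, the phenol oxygen at one terminus of the seco chain bonding to the carbenoid carbon at the other, and slow addition at high dilution keeps the closure ahead of intermolecular insertion. No stereocentre of consequence is created, since the new ether carbon is enolisable and becomes aromatic, and the remote (R)-carbinol is untouched. The step needs O–H insertion to win over addition to the Z-alkene, attack on ring A carbons, Wolff rearrangement and reaction at the carbinol oxygen; the nucleophilic phenol oxygen is the best partner for this electrophilic carbenoid, and the carbinol is blocked as its TIPS ether. The two hydroxyls of ring A are equivalent by symmetry, so either gives the same product.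

**Step 17**
Reactants: 26 macrocyclic 2-aryloxycyclohexane-1,3-dione
Product: 27 macrocyclic 2-aryloxy-1,3-bis(tert-butyldimethylsilyloxy)cyclohexa-1,3-diene with the ring A hydroxyl also silylated (tris-TBS, mixture of epimers at the sp3 ring carbon bearing the side chain)
Conditions: TBSOTf (4 equiv), Et3N (6 equiv), CH2Cl2, 0 °C → rt
Reagents that add atoms: tert-butyldimethylsilyl trifluoromethanesulfonate, CC(C)(C)[Si](C)(C)OS(=O)(=O)C(F)(F)F
Why: soft enolisation with silyl triflate and amine silylates the enol and the phenol and then converts the resulting vinylogous silyl ester into the bis-silyl dienol ether, a known preparation of 1,3-bis(silyloxy)cyclohexa-1,3-dienes from cyclohexane-1,3-diones.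

**Step 18**
Reactants: 27 tris-TBS macrocyclic bis-silyl dienol ether
Product: 28 tris-O-TBS, O-TIPS ether of the target (ring B aromatic, both ring B oxygens and the ring A oxygen as TBS ethers, carbinol as TIPS ether)
Conditions: DDQ (1.1 equiv), benzene, rt
Reagents that add atoms: none
Why: DDQ dehydrogenates the electron-rich cyclohexadiene by hydride abstraction from an allylic ring carbon followed by proton loss, a known aromatisation of bis-silyl enol ethers of cyclohexane-1,3-diones to resorcinol silyl ethers.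

**Step 19**
Reactants: 28 tris-O-TBS, O-TIPS ether of the target
Product: 29 target CNP0316989.2
Conditions: Bu4NF (6 equiv), AcOH (6 equiv), THF, 0 °C → rt
Reagents that add atoms: none
Why: fluoride-mediated desilylation removes the three aryl TBS ethers and the secondary TIPS ether, and acetic acid buffering protects the electron-rich polyphenol while no benzylic cation can form, so the carbinol configuration should be kept.

**Compound list**
1 | 1-bromo-3,5-dimethoxybenzene | COc1cc(Br)cc(OC)c1 | starting material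
2 | hex-5-yn-1-ol | OCCCCC#C | starting material
3 | 6-(3,5-dimethoxyphenyl)hex-5-yn-1-ol | COc1cc(cc(OC)c1)C#CCCCCO | intermediate
4 | 6-(3,5-dimethoxyphenyl)hexan-1-ol | COc1cc(CCCCCCO)cc(OC)c1 | intermediate
5 | 5-(6-bromohexyl)benzene-1,3-diol | Oc1cc(CCCCCCBr)cc(O)c1 | intermediate
6 | 1-(6-bromohexyl)-3,5-bis(tert-butyldimethylsilyloxy)benzene | BrCCCCCCc1cc(O[Si](C)(C)C(C)(C)C)cc(O[Si](C)(C)C(C)(C)C)c1 | intermediate
7 | {6-[3,5-bis(tert-butyldimethylsilyloxy)phenyl]hexyl}triphenylphosphonium bromide | [Br-].c1ccccc1[P+](c1ccccc1)(c1ccccc1)CCCCCCc1cc(O[Si](C)(C)C(C)(C)C)cc(O[Si](C)(C)C(C)(C)C)c1 | intermediate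
8 | 6-chlorohexan-1-ol | OCCCCCCCl | starting material
9 | 6-chlorohexanal | O=CCCCCCCl | intermediate
10 | {6-[3,5-bis(tert-butyldimethylsilyloxy)phenyl]hexylidene}triphenylphosphorane (ylide) | c1ccccc1P(c1ccccc1)(c1ccccc1)=CCCCCCc1cc(O[Si](C)(C)C(C)(C)C)cc(O[Si](C)(C)C(C)(C)C)c1 | intermediate
11 | 1,3-bis(tert-butyldimethylsilyloxy)-5-[(6Z)-12-chlorododec-6-en-1-yl]benzene | ClCCCCC/C=C\CCCCCc1cc(O[Si](C)(C)C(C)(C)C)cc(O[Si](C)(C)C(C)(C)C)c1 | intermediate
12 | (S)-glycidol | OC[C@H]1CO1 | starting material
13 | (R)-2-{[(4-methoxybenzyl)oxy]methyl}oxirane | COc1ccc(COC[C@H]2CO2)cc1 | intermediate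
14 | (6Z)-12-[3,5-bis(tert-butyldimethylsilyloxy)phenyl]dodec-6-en-1-ylmagnesium chloride | Cl[Mg]CCCCC/C=C\CCCCCc1cc(O[Si](C)(C)C(C)(C)C)cc(O[Si](C)(C)C(C)(C)C)c1 | intermediate
15 | (2R,9Z)-15-[3,5-bis(tert-butyldimethylsilyloxy)phenyl]-1-[(4-methoxybenzyl)oxy]pentadec-9-en-2-ol | COc1ccc(COC[C@H](O)CCCCCC/C=C\CCCCCc2cc(O[Si](C)(C)C(C)(C)C)cc(O[Si](C)(C)C(C)(C)C)c2)cc1 | intermediate
16 | (2R,9Z)-triisopropylsilyl ether of 15 | COc1ccc(COC[C@H](O[Si](C(C)C)(C(C)C)C(C)C)CCCCCC/C=C\CCCCCc2cc(O[Si](C)(C)C(C)(C)C)cc(O[Si](C)(C)C(C)(C)C)c2)cc1 | intermediate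
17 | (2R,9Z)-15-[3,5-bis(tert-butyldimethylsilyloxy)phenyl]-2-(triisopropylsilyloxy)pentadec-9-en-1-ol | OC[C@H](O[Si](C(C)C)(C(C)C)C(C)C)CCCCCC/C=C\CCCCCc1cc(O[Si](C)(C)C(C)(C)C)cc(O[Si](C)(C)C(C)(C)C)c1 | intermediate
18 | (2R,9Z)-15-[3,5-bis(tert-butyldimethylsilyloxy)phenyl]-2-(triisopropylsilyloxy)pentadec-9-enal | O=C[C@H](O[Si](C(C)C)(C(C)C)C(C)C)CCCCCC/C=C\CCCCCc1cc(O[Si](C)(C)C(C)(C)C)cc(O[Si](C)(C)C(C)(C)C)c1 | intermediate
19 | (3E,5R,12Z)-18-[3,5-bis(tert-butyldimethylsilyloxy)phenyl]-5-(triisopropylsilyloxy)octadeca-3,12-dien-2-one | CC(=O)/C=C/[C@H](O[Si](C(C)C)(C(C)C)C(C)C)CCCCCC/C=C\CCCCCc1cc(O[Si](C)(C)C(C)(C)C)cc(O[Si](C)(C)C(C)(C)C)c1 | intermediate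
20 | dimethyl malonate | COC(=O)CC(=O)OC | starting material
21 | dimethyl 2-[(5R,12Z)-18-[3,5-bis(tert-butyldimethylsilyloxy)phenyl]-2-oxo-5-(triisopropylsilyloxy)octadec-12-en-4-yl]malonate (C4 epimers) | CC(=O)CC(C(C(=O)OC)C(=O)OC)[C@H](O[Si](C(C)C)(C(C)C)C(C)C)CCCCCC/C=C\CCCCCc1cc(O[Si](C)(C)C(C)(C)C)cc(O[Si](C)(C)C(C)(C)C)c1 | intermediate
22 | methyl 6-[(1R,8Z)-14-(3,5-dihydroxyphenyl)-1-(triisopropylsilyloxy)tetradec-8-en-1-yl]-2,4-dioxocyclohexane-1-carboxylate (ring epimers) | COC(=O)C1C(=O)CC(=O)CC1[C@H](O[Si](C(C)C)(C(C)C)C(C)C)CCCCCC/C=C\CCCCCc1cc(O)cc(O)c1 | intermediate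
23 | 6-[(1R,8Z)-14-(3,5-dihydroxyphenyl)-1-(triisopropylsilyloxy)tetradec-8-en-1-yl]-2,4-dioxocyclohexane-1-carboxylic acid (ring epimers) | OC(=O)C1C(=O)CC(=O)CC1[C@H](O[Si](C(C)C)(C(C)C)C(C)C)CCCCCC/C=C\CCCCCc1cc(O)cc(O)c1 | intermediate
24 | 5-[(1R,8Z)-14-(3,5-dihydroxyphenyl)-1-(triisopropylsilyloxy)tetradec-8-en-1-yl]cyclohexane-1,3-dione | O=C1CC(CC(=O)C1)[C@H](O[Si](C(C)C)(C(C)C)C(C)C)CCCCCC/C=C\CCCCCc1cc(O)cc(O)c1 | intermediate
25 | 2-diazo-5-[(1R,8Z)-14-(3,5-dihydroxyphenyl)-1-(triisopropylsilyloxy)tetradec-8-en-1-yl]cyclohexane-1,3-dione | O=C1CC(CC(=O)C1=[N+]=[N-])[C@H](O[Si](C(C)C)(C(C)C)C(C)C)CCCCCC/C=C\CCCCCc1cc(O)cc(O)c1 | intermediate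
26 | 22-membered macrocyclic 2-aryloxycyclohexane-1,3-dione, (R)-carbinol TIPS ether, Z-alkene, one free ring A hydroxyl | Oc1cc2cc(c1)OC1C(=O)CC(CC1=O)[C@H](O[Si](C(C)C)(C(C)C)C(C)C)CCCCCC/C=C\CCCCC2 | intermediate
27 | macrocyclic 2-aryloxy-1,3-bis(tert-butyldimethylsilyloxy)cyclohexa-1,3-diene, ring A O-TBS, (R)-carbinol TIPS ether, Z-alkene | CC(C)(C)[Si](C)(C)Oc1cc2cc(c1)OC1=C(O[Si](C)(C)C(C)(C)C)CC(C=C1O[Si](C)(C)C(C)(C)C)[C@H](O[Si](C(C)C)(C(C)C)C(C)C)CCCCCC/C=C\CCCCC2 | intermediate
28 | tris-O-TBS, O-TIPS ether of the target (ring B aromatic) | CC(C)(C)[Si](C)(C)Oc1cc2cc(c1)Oc1c(O[Si](C)(C)C(C)(C)C)cc(cc1O[Si](C)(C)C(C)(C)C)[C@H](O[Si](C(C)C)(C(C)C)C(C)C)CCCCCC/C=C\CCCCC2 | intermediate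
29 | CNP0316989.2: 22-membered diaryl ether macrocycle, (R)-benzylic carbinol on ring B, Z-alkene, ring A phenol, ring B 2-aryloxyresorcinol | Oc1cc2cc(c1)Oc1c(O)cc(cc1O)[C@H](O)CCCCCC/C=C\CCCCC2 | target

**Step count**
- Total: 19 steps.
- Longest linear sequence: 17 steps (steps 1–5, 7, 9–19).

**Steps most likely to fail**

Step 16. Ring closure may be outpaced by intermolecular O–H insertion (oligomers), or the carbenoid may add to the Z-alkene or to the electron-rich ring A carbons. The fallback closes the same ether bond by macrocyclic Williamson alkylation and builds ring B afterwards. It sets out from aldehyde 18. Wittig olefination with ClCH2C(O)CH=PPh3 in toluene at 60 °C should give the (E)-chloromethyl enone F1. KHF2 in MeOH at rt should free the two ring A phenols selectively, aryl silyl ethers being cleaved ahead of the alkyl TIPS ether, to give the bis-phenol chloromethyl enone F2. K2CO3 with catalytic NaI in acetone at high dilution should then close the macrocyclic aryloxymethyl enone F3 by phenoxide displacement of the α-keto chloride. Treatment with dimethyl malonate 20 and NaOMe in MeOH should give the macrocyclic Michael adduct F4. Claisen closure through the aryloxy-substituted methylene should give the macrocyclic keto ester F5, and saponification should give the macrocyclic keto acid F6. Decarboxylation as in step 14 brings the route back at 26.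

Step 14. Methoxide may remove the γ-hydrogen of the enone, which is the carbinol hydrogen, and so erode the configuration; alternatively the conjugate addition next to the bulky silyloxy carbon may stall and revert. The fallback swaps the annulation partners so that the acceptor is a far less γ-acidic ester. It sets out from aldehyde 18. Wittig reaction with Ph3P=CHCO2Me in CH2Cl2 at rt should give the (E)-enoate F7. Methyl acetoacetate with NaOMe in MeOH should add to it to give the acetoacetate Michael adduct F8. On heating with more NaOMe, Dieckmann closure of the acetyl methyl onto the chain ester, with loss of the aryl silyl groups, should deliver the same cyclic keto ester 22. The hydroxide and acid stages of step 14 then lead on to 24.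

Step 18. Double enol silylation may be incomplete, or silicon may be lost before hydride abstraction so that the enone returns; DDQ may also go on to oxidise the newly benzylic silyl ether carbon. The fallback replaces hydride abstraction by a selenoxide elimination. It sets out from 26. TBSCl and imidazole in DMF should give the ring A silyl ether vinylogous silyl ester F9. LiN(iPr)2 in THF at −78 °C followed by PhSeCl should place selenium on the ring carbon next to the remaining carbonyl, trans to the side chain, giving the phenylselanyl ketone F10. Oxidation with mCPBA at −78 °C and warming with iPr2NH should trigger syn-elimination, and the resulting cyclohexadienone tautomerises to the resorcinol mono-silyl ether F11. Bu4NF with AcOH as in step 19 then gives the target 29.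

**Further compounds**
F1 | step 16 | (3E,5R,12Z)-18-[3,5-bis(tert-butyldimethylsilyloxy)phenyl]-1-chloro-5-(triisopropylsilyloxy)octadeca-3,12-dien-2-one | ClCC(=O)/C=C/[C@H](O[Si](C(C)C)(C(C)C)C(C)C)CCCCCC/C=C\CCCCCc1cc(O[Si](C)(C)C(C)(C)C)cc(O[Si](C)(C)C(C)(C)C)c1
F2 | step 16 | (3E,5R,12Z)-1-chloro-18-(3,5-dihydroxyphenyl)-5-(triisopropylsilyloxy)octadeca-3,12-dien-2-one | ClCC(=O)/C=C/[C@H](O[Si](C(C)C)(C(C)C)C(C)C)CCCCCC/C=C\CCCCCc1cc(O)cc(O)c1
F3 | step 16 | 22-membered macrocyclic aryloxymethyl (E)-enone, (R)-carbinol TIPS ether, Z-alkene, one free ring A hydroxyl | Oc1cc2cc(c1)OCC(=O)/C=C/[C@H](O[Si](C(C)C)(C(C)C)C(C)C)CCCCCC/C=C\CCCCC2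
F4 | step 16 | macrocyclic Michael adduct of dimethyl malonate to F3 | Oc1cc2cc(c1)OCC(=O)CC(C(C(=O)OC)C(=O)OC)[C@H](O[Si](C(C)C)(C(C)C)C(C)C)CCCCCC/C=C\CCCCC2
F5 | step 16 | macrocyclic methyl 3-aryloxy-2,4-dioxocyclohexane-1-carboxylate (4-methoxycarbonyl derivative of 26) | Oc1cc2cc(c1)OC1C(=O)CC(C(C(=O)OC)C1=O)[C@H](O[Si](C(C)C)(C(C)C)C(C)C)CCCCCC/C=C\CCCCC2
F6 | step 16 | macrocyclic 3-aryloxy-2,4-dioxocyclohexane-1-carboxylic acid (4-carboxy derivative of 26) | Oc1cc2cc(c1)OC1C(=O)CC(C(C(=O)O)C1=O)[C@H](O[Si](C(C)C)(C(C)C)C(C)C)CCCCCC/C=C\CCCCC2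
F7 | step 14 | methyl (2E,4R,11Z)-17-[3,5-bis(tert-butyldimethylsilyloxy)phenyl]-4-(triisopropylsilyloxy)heptadeca-2,11-dienoate | COC(=O)/C=C/[C@H](O[Si](C(C)C)(C(C)C)C(C)C)CCCCCC/C=C\CCCCCc1cc(O[Si](C)(C)C(C)(C)C)cc(O[Si](C)(C)C(C)(C)C)c1
F8 | step 14 | dimethyl 2-acetyl-3-[(1R,8Z)-14-[3,5-bis(tert-butyldimethylsilyloxy)phenyl]-1-(triisopropylsilyloxy)tetradec-8-en-1-yl]pentanedioate (epimers) | CC(=O)C(C(=O)OC)C(CC(=O)OC)[C@H](O[Si](C(C)C)(C(C)C)C(C)C)CCCCCC/C=C\CCCCCc1cc(O[Si](C)(C)C(C)(C)C)cc(O[Si](C)(C)C(C)(C)C)c1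
F9 | step 18 | macrocyclic 2-aryloxy-3-(tert-butyldimethylsilyloxy)cyclohex-2-en-1-one, ring A O-TBS | CC(C)(C)[Si](C)(C)Oc1cc2cc(c1)OC1=C(O[Si](C)(C)C(C)(C)C)CC(CC1=O)[C@H](O[Si](C(C)C)(C(C)C)C(C)C)CCCCCC/C=C\CCCCC2
F10 | step 18 | 6-phenylselanyl derivative of F9 | CC(C)(C)[Si](C)(C)Oc1cc2cc(c1)OC1=C(O[Si](C)(C)C(C)(C)C)CC(C([Se]c3ccccc3)C1=O)[C@H](O[Si](C(C)C)(C(C)C)C(C)C)CCCCCC/C=C\CCCCC2
F11 | step 18 | macrocyclic 2-aryloxyresorcinol mono-TBS ether, ring A O-TBS, carbinol TIPS ether | CC(C)(C)[Si](C)(C)Oc1cc2cc(c1)Oc1c(O)cc(cc1O[Si](C)(C)C(C)(C)C)[C@H](O[Si](C(C)C)(C(C)C)C(C)C)CCCCCC/C=C\CCCCC2
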